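## Analysis of the target

The target 23 is a (2S)-flavanone. Ring A is a phloroglucinol-type arene with free hydroxyls at C5 and C7, ring C is the chroman-4-one with its only stereocentre at C2, and ring B is a 4-hydroxy-3-methoxyphenyl group. C6, the carbon between the two ring A hydroxyls, carries a ten-carbon chain (C1''–C8'' counted from ring A, methyls on C3'' and C7''). The chain has an (E)-C2''=C3'' alkene, a secondary hydroxyl at C6'' of R configuration and a C7''=C8'' methylene. The two stereocentres lie more than ten bonds apart across a flat arene, so neither can steer the other and each has to be set by a reagent. C2 is base-labile: it is the β-carbon of an aryl ketone with O1 as a leaving group, so base opens ring C and racemises it, most easily once the ring A hydroxyls are free. The chain is acid-labile: the C2''=C3'' alkene can cyclise onto a flanking phenol and the allylic C6'' alcohol can ionise. Ring A must also be substituted at C6 and not at C8, and the two chain alkenes must be told apart. The strategy rests on one relation: the C6''(OH)–C7''(=C8''H2) unit is the 1,3-transposed form of an (E)-C6''=C7''–C8''H2OH allylic alcohol, which is what allylic oxidation of a geranyl terminus gives. The C6'' carbinol can therefore come from a hydroxyl-directed asymmetric epoxidation of that alkene, followed by reductive opening of the oxirane from the C8'' side.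

## Retrosynthetic reasoning

23 from 22. The last operation only removes the three aryl silyl ethers of 22. Silyl groups are chosen because their cleavage can be buffered to be neither acidic (chain) nor basic (C2). No skeletal bond is cut here.

22 from 21, and 21 from 20. The C7''=C8'' methylene and the free C6'' hydroxyl are traced back to epoxy iodide 21. In the forward sense a two-electron reduction at C8'' expels the oxirane oxygen from C7''. The C6''–O bond is never broken, so the configuration set in the epoxide is carried into the carbinol. Iodide 21 comes from epoxy alcohol 20 by substitution at the primary C8'' hydroxyl.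

20 from 19. The C6''–O and C7''–O bonds of the oxirane are cut to give allylic alcohol 19. This is the place to cut because the C8'' hydroxyl is the only group that distinguishes C6''=C7'' from C2''=C3'', and it is also the handle for a reagent-controlled Sharpless epoxidation. Both chain stereocentres of 20 are set in one step on the complete skeleton, so no chiral chain fragment has to be carried through the coupling. The forward reaction must choose one alkene face, leave C2''=C3'' alone and tolerate the ketone.

19 from 18. The C8''–O bond is cut. Allylic oxidation of 18 has to pick the (E)-methyl group of the terminal trisubstituted alkene, which is the normal site for this oxidation in a geranyl unit.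

18 from 17, and 17 from 13 and 16. The C6–C1'' bond is cut into aryl iodide 13 and geranylstannane 16. A Stille coupling is chosen because it needs no base, which suits both C2 and the aryl silyl ethers, and because it brings in the (E)-alkene ready-made. The 5-hydroxyl is left free for the coupling to keep the flank of C6 small, and is silylated afterwards (17 to 18) so that no phenol meets the oxidant or the epoxidation catalyst.

13 from 12, and 12 from 11. The C6–I bond is cut. In 12 only the chelated 5-hydroxyl is free, and it directs an electrophile to its ortho carbon C6. Compound 12 comes from triol 11 by silylation of the two non-chelated hydroxyls.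

11 from 10, and 10 from 4 and 9. The C2–C1' bond is cut into chromone 4 and arylboronic acid 9. An asymmetric conjugate addition then builds the C2 stereocentre from two flat, achiral pieces under catalyst control. The benzyl ethers of 10 are removed by hydrogenolysis to 11 before any alkene is in the molecule.

Starting materials. Chromone 4 comes from acetophenone 1 through dibenzyl ether 2 and enaminone 3, which adds the C2 carbon. Boronic acid 9 comes from bromophenol 5 through 6, 7 and 8. Stannane 16 comes from geraniol 14 through chloride 15.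

## Alternatives that were turned down

Alternative 1: Ring A is cut at C4a–C5, so the carbocycle is unfolded into a tricarbonyl arm on ring C.
- Forward key step: keto ester A2 is a (2S)-2-aryl-2,3-dihydropyran-4-one with a CH2–CO–CH(chain)–CO2Me arm on its enol ether carbon. Mg(OMe)2 turns it into the extended enolate, the future C4a attacks the ester carbon (the future C5), methanol leaves and the triketone tautomerises to the arene. The product is A1, with both ring A hydroxyls free.
- For it: the chain sits on the carbon between the two carbonyls that become C5 and C7, so the C6 versus C8 question cannot arise, and O5 and O7 need no protection. On this point it is stronger than the chosen route, which relies on a directing effect in an electrophilic iodination.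
- Against it: A2 has several enolisable sites, so O-acylation, aldol closure and retro-Claisen cleavage compete with the wanted C-acylation. The dienolate needed for the Claisen step is also the species that expels O1 from C2 (E1cB), and A1 is a 5,7-dihydroxyflavanone standing in alkoxide base. A2 also needs an enantioselective dihydropyranone synthesis and a separately made chiral chain with a second silyl group, which makes the sequence longer.
- Comparison: the chosen route never exposes C2 to base once it exists, and it takes rings A and C together from acetophenone 1.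

Alternative 2: Ring C is cut at C4–C4a.
- Forward key step: the (S)-3-aryloxy-3-arylpropanoic acid A4 is activated as its mixed anhydride with trifluoroacetic anhydride, buffered by 2,6-di-tert-butylpyridine, and acylates its own aryl ether ortho to oxygen to give A3.
- For it: the aryl ether of A4 has two equivalent ortho positions, so only the 6-substituted flavanone can form. Regiochemistry is settled by symmetry, which is better than by a directing effect, and no palladium coupling at a crowded carbon is needed.
- Against it: the complete chain is present when an acylium-type electrophile and trifluoroacetic acid are generated. That chain holds an electron-rich trisubstituted alkene two atoms from a very nucleophilic arene, a 1,1-disubstituted alkene and an allylic silyl ether. The buffer limits, but cannot exclude, protonation of C2''=C3'' with cyclisation. The β-aryloxy acid can also lose the phenol to give the cinnamic acid, and the benzylic C–O bond can ionise even with the 4'-oxygen as a carbonate; either event erases C2. Two kinds of protecting group and a chiral chain fragment are needed before the union.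
- Comparison: the chosen route is weaker on ring A regiochemistry. In return it keeps electrophiles and acid away from the chain, creates the chain stereocentre on the assembled skeleton, and uses one protecting group type late on.

Alternative 3: Ring C is cut at C3–C4 and C2–H.
- Forward key step: aldehyde A6 is a ring A benzaldehyde with a 1-arylvinyl ether on the ortho oxygen. A cationic monovalent rhodium catalyst ([Rh(cod)Cl]2, a chiral bisphosphine of the BINAP class, AgBF4) adds its formyl C–H across the vinyl ether to give A5.
- For it: ring C and C2 are formed in one neutral, atom-economical step with no stoichiometric by-product. On atom economy, and on the safety of C2 when it is created, it is at least as good as the conjugate addition used here.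
- Against it: insertion can go either way, giving the six-membered flavanone or a five-membered 2-aryl-2-methylbenzofuran-3-one. The formyl group lies between two ortho oxygens, so C–H activation is slow and decarbonylation competes. The unhindered C7''=C8'' methylene can bind the metal hydride and be isomerised. Which ortho oxygen of ring A carries the vinyl ether decides C6 versus C8, so the regiochemical problem is only moved. The acetal protecting groups of A5 need acid for removal, with the acid-sensitive chain in place.
- Comparison: the chosen route sets C2 by the well-mapped conjugate addition to a chromone and ends with buffered fluoride instead of acid.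

Key step: step 14

Locants: flavanone numbering (O1, C2–C4, C4a, C5–C8, C8a; ring B primed); chain C1''–C8'' from ring A.

Assumption: the (S) biaryl bisphosphine in step 5 is taken to give 2S, by analogy with the facial sense of such rhodium catalysts on cyclohex-2-enone. If a trial shows the opposite sense, the (R) ligand is used and nothing else changes.

## Route

Step 1
Reactants: 1 2,4,6-trihydroxyacetophenone
Product: 2 1-[2,4-bis(benzyloxy)-6-hydroxyphenyl]ethanone
Conditions: BnBr (2.1 equiv), K2CO3, DMF, rt
Reagents that add atoms: benzyl bromide, BrCc1ccccc1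
Why: Williamson etherification; the hydroxyl hydrogen-bonded to the acetyl carbonyl is the least reactive, so two equivalents of halide should stop at the dibenzyl ether and leave the phenol that closes ring C.

Step 2
Reactants: 2 1-[2,4-bis(benzyloxy)-6-hydroxyphenyl]ethanone
Product: 4 5,7-bis(benzyloxy)-4H-chromen-4-one, via enaminone 3 (not isolated)
Conditions: Me2NCH(OMe)2, toluene, 100 °C; then conc. HCl, CH2Cl2, 40 °C
Reagents that add atoms: N,N-dimethylformamide dimethyl acetal, COC(OC)N(C)C
Why: Enaminone condensation at the acetyl methyl group, then acid-promoted addition of the phenol and loss of dimethylamine (the standard enaminone route to 2,3-unsubstituted chromones); benzyl ethers tolerate the acid.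

Step 3
Reactants: 5 4-bromo-2-methoxyphenol
Product: 6 1-(benzyloxy)-4-bromo-2-methoxybenzene
Conditions: BnBr, K2CO3, acetone, reflux
Reagents that add atoms: benzyl bromide, BrCc1ccccc1
Why: Williamson etherification; masks the phenol for the lithiation and matches the protecting groups of 4.

Step 4
Reactants: 6 1-(benzyloxy)-4-bromo-2-methoxybenzene
Product: 9 [4-(benzyloxy)-3-methoxyphenyl]boronic acid, via aryllithium 7 (not isolated), via lithium aryltriisopropoxyborate 8 (not isolated)
Conditions: n-BuLi, THF, −78 °C; B(OiPr)3, −78 °C to rt; 1 M HCl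
Reagents that add atoms: triisopropyl borate, CC(C)OB(OC(C)C)OC(C)C; water, O
Why: Bromine–lithium exchange, trapping with the borate and hydrolysis; the lithium is para to the ether oxygen, so no ortho-lithiation pathway interferes.

Step 5
Reactants: 4 5,7-bis(benzyloxy)-4H-chromen-4-one; 9 [4-(benzyloxy)-3-methoxyphenyl]boronic acid
Product: 10 (2S)-5,7-bis(benzyloxy)-2-[4-(benzyloxy)-3-methoxyphenyl]chroman-4-one
Conditions: [Rh(OH)(cod)]2 (2.5 mol%), (S)-6,6'-dimethoxy-2,2'-bis[bis(3,4,5-trifluorophenyl)phosphino]biphenyl (5.5 mol%), 9 (2.5 equiv), toluene/H2O 10:1, 40 °C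
Reagents that add atoms: none
Why: Rhodium-catalysed asymmetric 1,4-addition of an arylboronic acid to a chromone (Hayashi–Miyaura reaction): the aryl group passes from boron to monovalent rhodium, adds across C2=C3, and water protonates the rhodium enolate; C2 is set by the chiral bisphosphine (see the assumption), and the electron-poor phosphine should speed turnover on this donor-substituted chromone while leaving the flavanone product alone.

Step 6
Reactants: 10 (2S)-5,7-bis(benzyloxy)-2-[4-(benzyloxy)-3-methoxyphenyl]chroman-4-one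
Product: 11 (2S)-5,7-dihydroxy-2-(4-hydroxy-3-methoxyphenyl)chroman-4-one
Conditions: H2 (1 atm), 10% Pd/C, EtOAc/MeOH, rt
Reagents that add atoms: none
Why: Hydrogenolysis of three benzyl aryl ethers under neutral conditions, which should not touch C2; it is placed before any alkene enters and is stopped once the ethers are gone, so that the benzylic C2–O1 bond is not cleaved.

Step 7
Reactants: 11 (2S)-5,7-dihydroxy-2-(4-hydroxy-3-methoxyphenyl)chroman-4-one
Product: 12 (2S)-7-(tert-butyldimethylsilyloxy)-2-[4-(tert-butyldimethylsilyloxy)-3-methoxyphenyl]-5-hydroxychroman-4-one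
Conditions: TBSCl (2.2 equiv), imidazole, DMF, 0 °C
Reagents that add atoms: tert-butyldimethylsilyl chloride, CC(C)(C)[Si](C)(C)Cl
Why: Silylation of the two non-chelated phenols; the 5-hydroxyl, hydrogen-bonded to C4=O, should stay free and then serves as the directing group for step 8.

Step 8
Reactants: 12 (2S)-7-(tert-butyldimethylsilyloxy)-2-[4-(tert-butyldimethylsilyloxy)-3-methoxyphenyl]-5-hydroxychroman-4-one
Product: 13 (2S)-7-(tert-butyldimethylsilyloxy)-2-[4-(tert-butyldimethylsilyloxy)-3-methoxyphenyl]-5-hydroxy-6-iodochroman-4-one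
Conditions: N-iodosuccinimide (1.0 equiv), DMF, 0 °C to rt, dark
Reagents that add atoms: N-iodosuccinimide, O=C1CCC(=O)N1I
Why: Electrophilic aromatic iodination under neutral conditions; in 5-hydroxy-7-O-protected flavonoids the free chelated phenol directs the electrophile to its ortho carbon C6, while C8 lies between two ether oxygens and ring B has no free phenol; the site is to be confirmed by the long-range coupling of the 5-OH proton.

Step 9
Reactants: 14 geraniol
Product: 15 geranyl chloride
Conditions: N-chlorosuccinimide, Me2S, CH2Cl2, −30 to 0 °C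
Reagents that add atoms: N-chlorosuccinimide, O=C1CCC(=O)N1Cl
Why: Corey–Kim chlorination of a primary allylic alcohol; chloride displaces the alkoxysulfonium group by SN2 without allylic shift, so the (E)-alkene is kept.

Step 10
Reactants: 15 geranyl chloride
Product: 16 tributyl[(2E)-3,7-dimethylocta-2,6-dienyl]stannane
Conditions: Bu3SnLi (from Bu3SnH and LiN(iPr)2), THF, −78 to 0 °C
Reagents that add atoms: tributyltin hydride (used as tributylstannyllithium), CCCC[SnH](CCCC)CCCC
Why: SN2 displacement of the primary allylic chloride by the stannyl anion, which gives the linear (E)-allylstannane.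

Step 11
Reactants: 13 (2S)-7-(tert-butyldimethylsilyloxy)-2-[4-(tert-butyldimethylsilyloxy)-3-methoxyphenyl]-5-hydroxy-6-iodochroman-4-one; 16 tributyl[(2E)-3,7-dimethylocta-2,6-dienyl]stannane
Product: 17 (2S)-7-(tert-butyldimethylsilyloxy)-2-[4-(tert-butyldimethylsilyloxy)-3-methoxyphenyl]-6-[(2E)-3,7-dimethylocta-2,6-dienyl]-5-hydroxychroman-4-one
Conditions: Pd(PPh3)4 (5 mol%), 16 (1.5 equiv), DMF, 90 °C
Reagents that add atoms: none
Why: Stille coupling of an aryl iodide with an allylstannane: zerovalent palladium inserts into C6–I, the allyl group is transferred from tin, and reductive elimination at the less substituted allyl terminus gives the linear (E)-geranyl arene; no base or fluoride is present, so C2 and the silyl ethers should survive.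

Step 12
Reactants: 17 (2S)-7-(tert-butyldimethylsilyloxy)-2-[4-(tert-butyldimethylsilyloxy)-3-methoxyphenyl]-6-[(2E)-3,7-dimethylocta-2,6-dienyl]-5-hydroxychroman-4-one
Product: 18 (2S)-5,7-bis(tert-butyldimethylsilyloxy)-2-[4-(tert-butyldimethylsilyloxy)-3-methoxyphenyl]-6-[(2E)-3,7-dimethylocta-2,6-dienyl]chroman-4-one
Conditions: TBSOTf (1.3 equiv), 2,6-lutidine, CH2Cl2, −20 to 0 °C
Reagents that add atoms: tert-butyldimethylsilyl trifluoromethanesulfonate, CC(C)(C)[Si](C)(C)OS(=O)(=O)C(F)(F)F
Why: Silylation of the hindered, chelated phenol needs the triflate; it removes the last acidic, metal-binding hydroxyl before the oxidations, and the weak base and low temperature should avoid silyl enol ether formation at C3.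

Step 13
Reactants: 18 (2S)-5,7-bis(tert-butyldimethylsilyloxy)-2-[4-(tert-butyldimethylsilyloxy)-3-methoxyphenyl]-6-[(2E)-3,7-dimethylocta-2,6-dienyl]chroman-4-one
Product: 19 (2S)-5,7-bis(tert-butyldimethylsilyloxy)-2-[4-(tert-butyldimethylsilyloxy)-3-methoxyphenyl]-6-[(2E,6E)-8-hydroxy-3,7-dimethylocta-2,6-dienyl]chroman-4-one
Conditions: SeO2 (0.3 equiv), t-BuOOH (3 equiv), salicylic acid (0.1 equiv), CH2Cl2, 0 °C to rt, stopped at partial conversion
Reagents that add atoms: selenium dioxide (catalytic oxygen carrier), O=[Se]=O; tert-butyl hydroperoxide (stoichiometric oxygen source), CC(C)(C)OO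
Why: Catalytic selenium dioxide allylic oxidation (ene reaction, then [2,3]-sigmatropic shift), which attacks the (E)-methyl group of the most accessible trisubstituted alkene; the terminal alkene is open, whereas C2''=C3'' is shielded by the arene with its two ortho silyl ethers, and at this temperature the ketone α-position should not react.

Step 14
Reactants: 19 (2S)-5,7-bis(tert-butyldimethylsilyloxy)-2-[4-(tert-butyldimethylsilyloxy)-3-methoxyphenyl]-6-[(2E,6E)-8-hydroxy-3,7-dimethylocta-2,6-dienyl]chroman-4-one
Product: 20 (2S)-5,7-bis(tert-butyldimethylsilyloxy)-2-[4-(tert-butyldimethylsilyloxy)-3-methoxyphenyl]-6-{(2E)-5-[(2R,3R)-3-(hydroxymethyl)-3-methyloxiran-2-yl]-3-methylpent-2-enyl}chroman-4-one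
Conditions: Ti(OiPr)4 (0.2 equiv), D-(−)-diethyl tartrate (0.24 equiv), t-BuOOH (2 equiv, anhydrous), 4 Å molecular sieves, CH2Cl2, −20 °C; non-basic work-up
Reagents that add atoms: tert-butyl hydroperoxide, CC(C)(C)OO
Why: Sharpless asymmetric epoxidation: the C8'' hydroxyl of 19 and the hydroperoxide exchange onto the tetravalent titanium tartrate dimer, and the bound peroxide oxygen is passed to the C6''=C7'' alkene of the bound allylic alkoxide. The closest known reaction type is the epoxidation of (E)-2-methylalk-2-en-1-ols, which is this substrate class. The oxirane is closed by a single concerted, suprafacial oxygen-atom transfer that forms C6''–O and C7''–O together, not by a stepwise displacement. The absolute configuration at C6'' and C7'' is set by the tartrate: by the usual face rule the D-(−) ester gives the (6''R,7''R) epoxide, which is to be confirmed on this substrate, for example by Mosher ester analysis after step 16. The trans relation of the two centres follows from the (E) geometry and the syn addition. Site selectivity between the two chain alkenes is needed and is secured by the C8'' hydroxyl, since only C6''=C7'' can be reached from the titanium to which that hydroxyl is bound. The ketone and the aryl silyl ethers should not bind titanium competitively, and with no base present at −20 °C the distant C2 centre neither influences the step nor is at risk.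

Step 15
Reactants: 20 (2S)-5,7-bis(tert-butyldimethylsilyloxy)-2-[4-(tert-butyldimethylsilyloxy)-3-methoxyphenyl]-6-{(2E)-5-[(2R,3R)-3-(hydroxymethyl)-3-methyloxiran-2-yl]-3-methylpent-2-enyl}chroman-4-one
Product: 21 (2S)-5,7-bis(tert-butyldimethylsilyloxy)-2-[4-(tert-butyldimethylsilyloxy)-3-methoxyphenyl]-6-{(2E)-5-[(2R,3S)-3-(iodomethyl)-3-methyloxiran-2-yl]-3-methylpent-2-enyl}chroman-4-one
Conditions: PPh3, imidazole, I2, CH2Cl2, 0 °C
Reagents that add atoms: iodine, II
Why: Garegg–Samuelsson iodination: iodide displaces the alkoxyphosphonium group at C8'' by SN2 while the oxirane is untouched; the descriptor at C7'' changes to S only because CH2I now outranks C6''.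

Step 16
Reactants: 21 (2S)-5,7-bis(tert-butyldimethylsilyloxy)-2-[4-(tert-butyldimethylsilyloxy)-3-methoxyphenyl]-6-{(2E)-5-[(2R,3S)-3-(iodomethyl)-3-methyloxiran-2-yl]-3-methylpent-2-enyl}chroman-4-one
Product: 22 (2S)-5,7-bis(tert-butyldimethylsilyloxy)-2-[4-(tert-butyldimethylsilyloxy)-3-methoxyphenyl]-6-[(2E,6R)-6-hydroxy-3,7-dimethylocta-2,7-dienyl]chroman-4-one
Conditions: Zn dust, AcOH (3 equiv), EtOH, rt
Reagents that add atoms: none
Why: Reductive opening of a 2,3-epoxy iodide: zinc inserts into the C8''–I bond and the organozinc expels the oxirane oxygen from C7'', which creates the C7''=C8'' methylene; the C6''–O bond is not broken, so C6'' keeps its configuration (R).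

Step 17
Reactants: 22 (2S)-5,7-bis(tert-butyldimethylsilyloxy)-2-[4-(tert-butyldimethylsilyloxy)-3-methoxyphenyl]-6-[(2E,6R)-6-hydroxy-3,7-dimethylocta-2,7-dienyl]chroman-4-one
Product: 23 (2S)-5,7-dihydroxy-2-(4-hydroxy-3-methoxyphenyl)-6-[(2E,6R)-6-hydroxy-3,7-dimethylocta-2,7-dienyl]chroman-4-one
Conditions: HF·pyridine, pyridine, THF, 0 °C to rt
Reagents that add atoms: none
Why: Fluoride cleavage of the three aryl silyl ethers; the pyridine buffer should keep the medium from being acidic enough to cyclise the chain onto a phenol or basic enough to open ring C.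

## Compound list

1 | 2,4,6-trihydroxyacetophenone | CC(=O)c1c(O)cc(O)cc1O | starting material
2 | 1-[2,4-bis(benzyloxy)-6-hydroxyphenyl]ethanone | CC(=O)c1c(O)cc(OCc2ccccc2)cc1OCc1ccccc1 | intermediate
3 | (2E)-1-[2,4-bis(benzyloxy)-6-hydroxyphenyl]-3-(dimethylamino)prop-2-en-1-one | CN(C)/C=C/C(=O)c1c(O)cc(OCc2ccccc2)cc1OCc1ccccc1 | intermediate
4 | 5,7-bis(benzyloxy)-4H-chromen-4-one | O=c1ccoc2cc(OCc3ccccc3)cc(OCc3ccccc3)c12 | intermediate
5 | 4-bromo-2-methoxyphenol | COc1cc(Br)ccc1O | starting material
6 | 1-(benzyloxy)-4-bromo-2-methoxybenzene | COc1cc(Br)ccc1OCc1ccccc1 | intermediate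
7 | [4-(benzyloxy)-3-methoxyphenyl]lithium | [Li]c1ccc(OCc2ccccc2)c(OC)c1 | intermediate
8 | lithium [4-(benzyloxy)-3-methoxyphenyl]tri(propan-2-yloxy)borate | [Li+].CC(C)O[B-](OC(C)C)(OC(C)C)c1ccc(OCc2ccccc2)c(OC)c1 | intermediate
9 | [4-(benzyloxy)-3-methoxyphenyl]boronic acid | OB(O)c1ccc(OCc2ccccc2)c(OC)c1 | intermediate
10 | (2S)-5,7-bis(benzyloxy)-2-[4-(benzyloxy)-3-methoxyphenyl]chroman-4-one | O=C1C[C@@H](c2ccc(OCc3ccccc3)c(OC)c2)Oc2cc(OCc3ccccc3)cc(OCc3ccccc3)c21 | intermediate
11 | (2S)-5,7-dihydroxy-2-(4-hydroxy-3-methoxyphenyl)chroman-4-one | O=C1C[C@@H](c2ccc(O)c(OC)c2)Oc2cc(O)cc(O)c21 | intermediate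
12 | (2S)-7-(tert-butyldimethylsilyloxy)-2-[4-(tert-butyldimethylsilyloxy)-3-methoxyphenyl]-5-hydroxychroman-4-one | O=C1C[C@@H](c2ccc(O[Si](C)(C)C(C)(C)C)c(OC)c2)Oc2cc(O[Si](C)(C)C(C)(C)C)cc(O)c21 | intermediate
13 | (2S)-7-(tert-butyldimethylsilyloxy)-2-[4-(tert-butyldimethylsilyloxy)-3-methoxyphenyl]-5-hydroxy-6-iodochroman-4-one | O=C1C[C@@H](c2ccc(O[Si](C)(C)C(C)(C)C)c(OC)c2)Oc2cc(O[Si](C)(C)C(C)(C)C)c(I)c(O)c21 | intermediate
14 | geraniol, (2E)-3,7-dimethylocta-2,6-dien-1-ol | CC(C)=CCC/C(C)=C/CO | starting material
15 | geranyl chloride, (2E)-1-chloro-3,7-dimethylocta-2,6-diene | CC(C)=CCC/C(C)=C/CCl | intermediate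
16 | tributyl[(2E)-3,7-dimethylocta-2,6-dienyl]stannane | CC(C)=CCC/C(C)=C/C[Sn](CCCC)(CCCC)CCCC | intermediate
17 | (2S)-7-(tert-butyldimethylsilyloxy)-2-[4-(tert-butyldimethylsilyloxy)-3-methoxyphenyl]-6-[(2E)-3,7-dimethylocta-2,6-dienyl]-5-hydroxychroman-4-one | CC(C)=CCC/C(C)=C/Cc1c(O[Si](C)(C)C(C)(C)C)cc2c(c1O)C(=O)C[C@@H](c1ccc(O[Si](C)(C)C(C)(C)C)c(OC)c1)O2 | intermediate
18 | (2S)-5,7-bis(tert-butyldimethylsilyloxy)-2-[4-(tert-butyldimethylsilyloxy)-3-methoxyphenyl]-6-[(2E)-3,7-dimethylocta-2,6-dienyl]chroman-4-one | CC(C)=CCC/C(C)=C/Cc1c(O[Si](C)(C)C(C)(C)C)cc2c(c1O[Si](C)(C)C(C)(C)C)C(=O)C[C@@H](c1ccc(O[Si](C)(C)C(C)(C)C)c(OC)c1)O2 | intermediate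
19 | (2S)-5,7-bis(tert-butyldimethylsilyloxy)-2-[4-(tert-butyldimethylsilyloxy)-3-methoxyphenyl]-6-[(2E,6E)-8-hydroxy-3,7-dimethylocta-2,6-dienyl]chroman-4-one | OC/C(C)=C/CC/C(C)=C/Cc1c(O[Si](C)(C)C(C)(C)C)cc2c(c1O[Si](C)(C)C(C)(C)C)C(=O)C[C@@H](c1ccc(O[Si](C)(C)C(C)(C)C)c(OC)c1)O2 | intermediate
20 | (2S)-5,7-bis(tert-butyldimethylsilyloxy)-2-[4-(tert-butyldimethylsilyloxy)-3-methoxyphenyl]-6-{(2E)-5-[(2R,3R)-3-(hydroxymethyl)-3-methyloxiran-2-yl]-3-methylpent-2-enyl}chroman-4-one | OC[C@@]1(C)O[C@@H]1CC/C(C)=C/Cc1c(O[Si](C)(C)C(C)(C)C)cc2c(c1O[Si](C)(C)C(C)(C)C)C(=O)C[C@@H](c1ccc(O[Si](C)(C)C(C)(C)C)c(OC)c1)O2 | intermediate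
21 | (2S)-5,7-bis(tert-butyldimethylsilyloxy)-2-[4-(tert-butyldimethylsilyloxy)-3-methoxyphenyl]-6-{(2E)-5-[(2R,3S)-3-(iodomethyl)-3-methyloxiran-2-yl]-3-methylpent-2-enyl}chroman-4-one | IC[C@@]1(C)O[C@@H]1CC/C(C)=C/Cc1c(O[Si](C)(C)C(C)(C)C)cc2c(c1O[Si](C)(C)C(C)(C)C)C(=O)C[C@@H](c1ccc(O[Si](C)(C)C(C)(C)C)c(OC)c1)O2 | intermediate
22 | (2S)-5,7-bis(tert-butyldimethylsilyloxy)-2-[4-(tert-butyldimethylsilyloxy)-3-methoxyphenyl]-6-[(2E,6R)-6-hydroxy-3,7-dimethylocta-2,7-dienyl]chroman-4-one | C=C(C)[C@H](O)CC/C(C)=C/Cc1c(O[Si](C)(C)C(C)(C)C)cc2c(c1O[Si](C)(C)C(C)(C)C)C(=O)C[C@@H](c1ccc(O[Si](C)(C)C(C)(C)C)c(OC)c1)O2 | intermediate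
23 | (2S)-5,7-dihydroxy-2-(4-hydroxy-3-methoxyphenyl)-6-[(2E,6R)-6-hydroxy-3,7-dimethylocta-2,7-dienyl]chroman-4-one | C=C(C)[C@H](O)CC/C(C)=C/Cc1c(O)cc2c(c1O)C(=O)C[C@@H](c1ccc(O)c(OC)c1)O2 | target

## Step count and least certain steps

Total step count: 17. Longest linear sequence: 13 steps (steps 1, 2, 5, 6, 7, 8, 11, 12, 13, 14, 15, 16, 17).

**Step 14 (key step).**
- What may go wrong: the catalyst could be held back by binding of titanium to the flavanone carbonyl, or to a phenol set free by loss of the labile 5-O-silyl group. The Lewis acid could also open the oxirane at its tertiary carbon C7'', by attack of the C2''=C3'' alkene or of isopropoxide. Either process lowers conversion and facial selectivity.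
- Fallback: the oxidation, epoxidation and transposition are moved from the flavanone to the chain, where no ketone or arene is present. It sets out from geraniol 14 and iodide 13 and comes back at target 23.
 - Acetylation of 14 gives geranyl acetate F1.
 - SeO2/t-BuOOH oxidation gives the hydroxy acetate F2; the crude product is treated with NaBH4 to return over-oxidised material.
 - Ti(OiPr)4, D-(−)-diethyl tartrate and t-BuOOH give the epoxy alcohol F3.
 - PPh3, imidazole and I2 give the epoxy iodide F4.
 - Zinc and acetic acid give the (6R)-hydroxy acetate F5.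
 - TBSCl and imidazole give the silyl ether F6.
 - K2CO3 in methanol gives the allylic alcohol F7.
 - N-chlorosuccinimide and Me2S give the chloride F8, and Bu3SnLi gives the stannane F9.
 - Stille coupling of F9 with 13 under the conditions of step 11 gives the flavanone F10.
 - HF·pyridine with pyridine removes all three silyl groups and gives 23.

**Step 5.**
- What may go wrong: aryl transfer to a chromone carrying two donor oxygens may be slow, so protodeboronation of the electron-rich boronic acid could win. Face selectivity may be incomplete, and the product may suffer 1,2-addition or ring opening.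
- Fallback: the stereocentre is obtained by resolution instead of asymmetric catalysis, setting out from 4 and 9 and coming back at 10. Addition with an achiral divalent palladium catalyst (Pd(O2CCF3)2, 2,2'-bipyridine) gives the racemic flavanone F11. Kinetic resolution by asymmetric transfer hydrogenation follows, with RuCl(TsDPEN)(p-cymene) and HCO2H/Et3N, using the catalyst enantiomer that reduces the (2R)-ketone faster. This converts the unwanted enantiomer into the cis-flavan-4-ol F12 and leaves 10.

**Step 11.**
- What may go wrong: oxidative addition at a carbon with two ortho substituents is slow, so protodeiodination may compete. Allylic transposition may attach the chain through C3'', and E/Z scrambling may occur through η3-allyl palladium species.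
- Fallback: the polarity of the coupling is reversed, setting out from 13 and coming back at 17. Miyaura borylation of 13 (PdCl2(dppf), bis(pinacolato)diboron, KOAc, dioxane) gives the aryl pinacolboronate F13. This is coupled with geranyl bromide (Pd2(dba)3, anhydrous K2CO3, toluene), so that the geranyl group enters as an allyl electrophile and is attacked at its unsubstituted terminus.

**Step 13.**
- What may go wrong: oxidation may occur at another allylic position (C1'', C4'' or C5''), or run on to the aldehyde level. Ring C may be dehydrogenated at C2–C3, the Riley-type reaction of flavanones.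
- Fallback: the C8'' oxygen is brought in by carbon–carbon bond exchange instead of C–H oxidation, setting out from 18 and coming back at 19. Cross-metathesis of the terminal isopropylidene group of 18 with methacrolein gives the (2E,6E)-enal F14; the catalyst is the second-generation Hoveyda–Grubbs catalyst RuCl2(=CH-C6H4-2-OiPr)(H2IMes) in CH2Cl2 at 40 °C. Luche reduction (NaBH4, CeCl3, MeOH, −78 °C) then reduces the enal in the presence of the hindered aryl ketone. The same reduction would also return material that step 13 over-oxidises.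

## Further compounds

F1 | step 14 | geranyl acetate, (2E)-3,7-dimethylocta-2,6-dienyl acetate | CC(C)=CCC/C(C)=C/COC(C)=O
F2 | step 14 | (2E,6E)-8-hydroxy-3,7-dimethylocta-2,6-dienyl acetate | OC/C(C)=C/CC/C(C)=C/COC(C)=O
F3 | step 14 | (2E)-5-[(2R,3R)-3-(hydroxymethyl)-3-methyloxiran-2-yl]-3-methylpent-2-enyl acetate | OC[C@@]1(C)O[C@@H]1CC/C(C)=C/COC(C)=O
F4 | step 14 | (2E)-5-[(2R,3S)-3-(iodomethyl)-3-methyloxiran-2-yl]-3-methylpent-2-enyl acetate | IC[C@@]1(C)O[C@@H]1CC/C(C)=C/COC(C)=O
F5 | step 14 | (2E,6R)-6-hydroxy-3,7-dimethylocta-2,7-dienyl acetate | C=C(C)[C@H](O)CC/C(C)=C/COC(C)=O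
F6 | step 14 | (2E,6R)-6-(tert-butyldimethylsilyloxy)-3,7-dimethylocta-2,7-dienyl acetate | C=C(C)[C@H](O[Si](C)(C)C(C)(C)C)CC/C(C)=C/COC(C)=O
F7 | step 14 | (2E,6R)-6-(tert-butyldimethylsilyloxy)-3,7-dimethylocta-2,7-dien-1-ol | C=C(C)[C@H](O[Si](C)(C)C(C)(C)C)CC/C(C)=C/CO
F8 | step 14 | tert-butyl{[(3R,6E)-8-chloro-2,6-dimethylocta-1,6-dien-3-yl]oxy}dimethylsilane | C=C(C)[C@H](O[Si](C)(C)C(C)(C)C)CC/C(C)=C/CCl
F9 | step 14 | tributyl[(2E,6R)-6-(tert-butyldimethylsilyloxy)-3,7-dimethylocta-2,7-dienyl]stannane | C=C(C)[C@H](O[Si](C)(C)C(C)(C)C)CC/C(C)=C/C[Sn](CCCC)(CCCC)CCCC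
F10 | step 14 | (2S)-7-(tert-butyldimethylsilyloxy)-2-[4-(tert-butyldimethylsilyloxy)-3-methoxyphenyl]-6-[(2E,6R)-6-(tert-butyldimethylsilyloxy)-3,7-dimethylocta-2,7-dienyl]-5-hydroxychroman-4-one | C=C(C)[C@H](O[Si](C)(C)C(C)(C)C)CC/C(C)=C/Cc1c(O[Si](C)(C)C(C)(C)C)cc2c(c1O)C(=O)C[C@@H](c1ccc(O[Si](C)(C)C(C)(C)C)c(OC)c1)O2
F11 | step 5 | racemic 5,7-bis(benzyloxy)-2-[4-(benzyloxy)-3-methoxyphenyl]chroman-4-one | O=C1CC(c2ccc(OCc3ccccc3)c(OC)c2)Oc2cc(OCc3ccccc3)cc(OCc3ccccc3)c21
F12 | step 5 | (2R,4R)-5,7-bis(benzyloxy)-2-[4-(benzyloxy)-3-methoxyphenyl]chroman-4-ol | O[C@@H]1C[C@H](c2ccc(OCc3ccccc3)c(OC)c2)Oc2cc(OCc3ccccc3)cc(OCc3ccccc3)c21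
F13 | step 11 | (2S)-7-(tert-butyldimethylsilyloxy)-2-[4-(tert-butyldimethylsilyloxy)-3-methoxyphenyl]-5-hydroxy-6-(4,4,5,5-tetramethyl-1,3,2-dioxaborolan-2-yl)chroman-4-one | O=C1C[C@@H](c2ccc(O[Si](C)(C)C(C)(C)C)c(OC)c2)Oc2cc(O[Si](C)(C)C(C)(C)C)c(B3OC(C)(C)C(C)(C)O3)c(O)c21
F14 | step 13 | (2S)-5,7-bis(tert-butyldimethylsilyloxy)-2-[4-(tert-butyldimethylsilyloxy)-3-methoxyphenyl]-6-[(2E,6E)-3,7-dimethyl-8-oxoocta-2,6-dienyl]chroman-4-one | O=C/C(C)=C/CC/C(C)=C/Cc1c(O[Si](C)(C)C(C)(C)C)cc2c(c1O[Si](C)(C)C(C)(C)C)C(=O)C[C@@H](c1ccc(O[Si](C)(C)C(C)(C)C)c(OC)c1)O2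
A1 | alternative 1 | (2S)-6-[(2E,6R)-6-(tert-butyldimethylsilyloxy)-3,7-dimethylocta-2,7-dienyl]-5,7-dihydroxy-2-[3-methoxy-4-(triisopropylsilyloxy)phenyl]chroman-4-one | C=C(C)[C@H](O[Si](C)(C)C(C)(C)C)CC/C(C)=C/Cc1c(O)cc2c(c1O)C(=O)C[C@@H](c1ccc(O[Si](C(C)C)(C(C)C)C(C)C)c(OC)c1)O2
A2 | alternative 1 | methyl 2-[(2E,6R)-6-(tert-butyldimethylsilyloxy)-3,7-dimethylocta-2,7-dienyl]-4-{(2S)-2-[3-methoxy-4-(triisopropylsilyloxy)phenyl]-4-oxo-2,3-dihydropyran-6-yl}-3-oxobutanoate | COC(=O)C(C/C=C(C)/CC[C@@H](O[Si](C)(C)C(C)(C)C)C(C)=C)C(=O)CC1=CC(=O)C[C@@H](c2ccc(O[Si](C(C)C)(C(C)C)C(C)C)c(OC)c2)O1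
A3 | alternative 2 | allyl 4-{(2S)-5,7-bis(tert-butyldimethylsilyloxy)-6-[(2E,6R)-6-(tert-butyldimethylsilyloxy)-3,7-dimethylocta-2,7-dienyl]-4-oxochroman-2-yl}-2-methoxyphenyl carbonate | C=C(C)[C@H](O[Si](C)(C)C(C)(C)C)CC/C(C)=C/Cc1c(O[Si](C)(C)C(C)(C)C)cc2c(c1O[Si](C)(C)C(C)(C)C)C(=O)C[C@@H](c1ccc(OC(=O)OCC=C)c(OC)c1)O2
A4 | alternative 2 | (3S)-3-[4-(allyloxycarbonyloxy)-3-methoxyphenyl]-3-{3,5-bis(tert-butyldimethylsilyloxy)-4-[(2E,6R)-6-(tert-butyldimethylsilyloxy)-3,7-dimethylocta-2,7-dienyl]phenoxy}propanoic acid | OC(=O)C[C@@H](c1ccc(OC(=O)OCC=C)c(OC)c1)Oc1cc(O[Si](C)(C)C(C)(C)C)c(C/C=C(C)/CC[C@@H](O[Si](C)(C)C(C)(C)C)C(C)=C)c(O[Si](C)(C)C(C)(C)C)c1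
A5 | alternative 3 | (2S)-6-[(2E,6R)-6-(tert-butyldimethylsilyloxy)-3,7-dimethylocta-2,7-dienyl]-5,7-bis(methoxymethoxy)-2-[3-methoxy-4-(methoxymethoxy)phenyl]chroman-4-one | C=C(C)[C@H](O[Si](C)(C)C(C)(C)C)CC/C(C)=C/Cc1c(OCOC)cc2c(c1OCOC)C(=O)C[C@@H](c1ccc(OCOC)c(OC)c1)O2
A6 | alternative 3 | 3-[(2E,6R)-6-(tert-butyldimethylsilyloxy)-3,7-dimethylocta-2,7-dienyl]-2,4-bis(methoxymethoxy)-6-{1-[3-methoxy-4-(methoxymethoxy)phenyl]vinyloxy}benzaldehyde | O=Cc1c(OCOC)c(C/C=C(C)/CC[C@@H](O[Si](C)(C)C(C)(C)C)C(C)=C)c(OCOC)cc1OC(=C)c1ccc(OCOC)c(OC)c1
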